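A closed, stirred vessel holds a racemate of left-handed and right-handed substrate with a single-handed partner, and partner takes each hand at its own pace.

| flask | left-handed substrate | right-handed substrate | partner | remark | time |
|---|---|---|---|---|---|
| beta | 36 mM | 36 mM | 59 mM | run made earlier |  |
| epsilon | 36 mM | 36 mM | 120 mM | run made earlier |  |
| gamma | 36 mM | 36 mM | 210 mM | run made earlier |  |
| Monday's | 36 mM | 36 mM | 50.0 mM |  | 50 min |
| Sunday's | 36 mM | 36 mM | 80.0 mM |  | 50 min |
| Thursday's | 36 mM | 36 mM | 100 mM |  | 50 min |
| Saturday's | 36 mM | 36 mM | 150 mM |  | 50 min |
| Tuesday's | 36 mM | 36 mM | 250 mM |  | 50 min |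

| run | time / min | left-handed product / % | right-handed product / % |
|---|---|---|---|
| beta | 4.00 | 24.4 | 9.7 |
| beta | 12.0 | 34.1 | 20.2 |
| beta | 25.0 | 39.5 | 24.8 |
| beta | 40.0 | 39.4 | 26.3 |
| beta | 50.0 | 42.9 | 29.5 |
| epsilon | 4.00 | 36.1 | 20.2 |
| epsilon | 8.00 | 45.4 | 31.1 |
| epsilon | 15.0 | 47.4 | 37.1 |
| epsilon | 25.0 | 46.9 | 42.5 |
| epsilon | 50.0 | 49.8 | 45.3 |
| gamma | 4.00 | 44.9 | 32.0 |
| gamma | 8.00 | 48.0 | 42.3 |
| gamma | 15.0 | 51.0 | 46.7 |
| gamma | 25.0 | 47.8 | 48.2 |
| gamma | 50.0 | 49.8 | 48.6 |

(each reading ± 1 percentage point)

- partner is single-handed; left-handed substrate and right-handed substrate are mirror images of each other, charged as a racemate, each of them at the stated concentration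
- the analysis behind the earlier runs scatters by 1 percentage point, standard deviation
- steps that have been proposed: partner + left-handed substrate -> left-handed product; partner + right-handed substrate -> right-handed product; left-handed substrate <-> achiral form; right-handed substrate <-> achiral form; partner <-> dormant form
- an excess is the difference of the two amounts in percent of their sum
- "hardly changes" means that all values lie within two and a half points (for a concentration: within two and a half percent of the largest)
- the handed part of partner does not stay in what it makes, so the products of the two hands are mirror images too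

- excess of left-handed product over right-handed product at the end for Monday's, Sunday's, Thursday's, Saturday's, Tuesday's, in this order
- the course of these numbers from the first flask to the last (hardly changes / falls all the way / rises all the way / rises, then falls / falls, then rises)

I write the balance of the reagent charged in the smaller amount. In Monday's flask that is partner, the limiting reagent, with 50.0 mM against 72.0 mM of both substrates together. Monday's cover is 0.694: partner charged over both substrates charged.

The epsilon run at 4.00 min reads 36.1% and 20.2%. Each hand is half the charge, so the logarithms of the fractions left give a selectivity factor s of 2.47, as a reading. If y of the right-handed substrate is left, y^s of the left-handed is left. If each partner ends in product, the two leftovers sum to 0.611, so y is 0.463. The excess, (y − y^s)/(2 − y − y^s), is then 22.6% for Monday's flask.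

The weak link is that assumption about partner. The beta run has a cover of 0.819, but its products read 72.4% at 50.0 min, so 0.884 of its cover shows as product. Scaling Monday's cover by that share leaves leftovers of 0.773, y of 0.549 and an excess of 26.3%, which I commit to. The gamma run, at cover 2.92, reads 1.22% at 50.0 min, so I expect the row to fall as cover climbs.

The forecast gives 26%, 15%, 9%, 3% and 0.8%, a course that falls all the way, and finds “no sign of racemisation through the achiral form”.

The flasks give 23.4%, 12.5%, 7.71%, 3.16% and 1.42%, a course that falls all the way; Monday's value lies above my first reckoning and below my second.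

partner + left-handed substrate → left-handed product (k = 0.0610 M⁻¹ s⁻¹); partner + right-handed substrate → right-handed product (k = 0.0270 M⁻¹ s⁻¹); left-handed substrate ⇌ achiral form (K = 0.850, k = 2.50 × 10⁻⁴ s⁻¹); right-handed substrate ⇌ achiral form (K = 0.850, k = 2.50 × 10⁻⁴ s⁻¹); partner ⇌ dormant form (K = 0.430, k = 3.10 × 10⁻⁴ s⁻¹) Monday's flask holds 11.5% achiral form at 50.0 min, yet the time allowed, set beside a tenfold time, makes no difference to its excess. Monday's products fill 0.906 of Monday's cover. Sunday's cover is 1.11, and its products fill 0.772 of that: of 80.0 mM partner, 61.7 mM stands in products, 11.9 mM remains as partner and 6.36 mM is dormant form.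

Readings and results were generated by integration for substances that don't exist.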